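**Assumption:** the target SMILES has no stereocentres and no E/Z-defined alkenes, so triquetrumone A is achiral and no enantiocontrol is needed. Compound 2 can be purchased, which would save step 1.

## Retrosynthetic overview

1. The furan ring (C3–C1' and C2–O2' bonds) is cut in one operation: a formal [3+2] union of a 2-aminochromone (C3 nucleophile, C2 electrophile) with 2-hydroxy-3-prenyl-1,4-benzoquinone.
2. The quinone comes from oxidative dearomatisation (CAN) of 1,2,4-trimethoxy-3-prenylbenzene, itself made by ortho-lithiation/prenylation of 1,2,4-trimethoxybenzene.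
3. The aminochromone comes from C2v-symmetric 2-methylphloroglucinol: desymmetrising Hoesch acetylation, CS2/MeI pyrone annulation, chromenylation at C8/O7, then SMe-to-pyrrolidine exchange.
4. Ring order: A ring (given), then γ-pyrone, then 2,2-dimethylpyran; the B ring arrives as a quinone and the furan forms last, re-aromatising B.

## Route

**Step 1**
Reactants: 1, 2-methylphloroglucinol
Product: 2, 1-(2,4,6-trihydroxy-3-methylphenyl)ethan-1-one
Conditions: MeCN, ZnCl2, HCl(g), Et2O, 0 °C; then H2O, 100 °C
Reagents that add atoms: acetonitrile, CC#N; water, O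
Why: Houben–Hoesch acylation; the two free ring positions of 1 are equivalent, so mono-acylation gives a single ketone, and the precipitating ketiminium salt prevents diacylation.

**Step 2**
Reactants: 2
Product: 3, 5,7-dihydroxy-6-methyl-2-(methylsulfanyl)-4H-chromen-4-one
Conditions: t-BuOK (5 equiv), CS2, THF, 0 °C to rt; then MeI (1.05 equiv), 0 °C; aq. HCl
Reagents that add atoms: carbon disulfide, S=C=S; iodomethane, CI
Why: Enolate addition to CS2, closure of an ortho phenoxide onto the dithiocarboxylate (2-thioxo-coumarin/2-mercaptochromone), then selective S-methylation; closure should favour the less hindered 6-OH because the 2-OH is buttressed by the methyl into the C=O chelate, giving the 6-methyl isomer (any 8-methyl isomer is removed here).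

**Step 3**
Reactants: 3; 4, prenal (3-methylbut-2-enal)
Product: 5, 5-hydroxy-6,8,8-trimethyl-2-(methylsulfanyl)-4H,8H-pyrano[2,3-h]chromen-4-one
Conditions: prenal (2 equiv), EDDA (20 mol %), xylene/DMF, 120–130 °C
Reagents that add atoms: prenal (4), CC(C)=CC=O
Why: Phenol–enal chromenylation (Knoevenagel-type C-alkylation, then oxa-6π electrocyclisation of the o-quinone methide); C6 is blocked by methyl, so only C8 can react and only O7 can close, giving the angular pyran.

**Step 4**
Reactants: 5; 6, pyrrolidine
Product: 7, 5-hydroxy-6,8,8-trimethyl-2-(pyrrolidin-1-yl)-4H,8H-pyrano[2,3-h]chromen-4-one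
Conditions: pyrrolidine (5 equiv), EtOH, 80 °C, N2 sweep (removes MeSH)
Reagents that add atoms: pyrrolidine (6), C1CCNC1
Why: Addition–elimination (vinylogous acyl substitution) at C2 of the vinylogous thioester, activated by the chelated C4=O, gives a tertiary enaminone that is nucleophilic at C3.

**Step 5**
Reactants: 8, 1,2,4-trimethoxybenzene; 9, prenyl bromide
Product: 10, 1,2,4-trimethoxy-3-(3-methylbut-2-en-1-yl)benzene
Conditions: n-BuLi, TMEDA, THF, 0 °C; CuBr·SMe2 (cat.), prenyl bromide, −78 °C to rt
Reagents that add atoms: prenyl bromide (9), CC(C)=CCBr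
Why: Directed ortho-metalation occurs at C3, between the 2- and 4-methoxy groups, and the aryl-copper species is alkylated at the primary carbon (SN2) of prenyl bromide.

**Step 6**
Reactants: 10
Product: 11, 2-methoxy-3-prenyl-1,4-benzoquinone
Conditions: CAN (2.5 equiv), MeCN/H2O, 0 °C, 15 min
Reagents that add atoms: water, O
Why: CAN oxidative demethylation of the para-dimethoxy pair dearomatises the ring to the p-quinone; the 2-OMe is retained and the trisubstituted prenyl alkene tolerates short exposure.

**Step 7**
Reactants: 11
Product: 12, 2-hydroxy-3-prenyl-1,4-benzoquinone (used at once)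
Conditions: 1 M NaOH, THF/H2O, 0 °C, N2, 20 min; then 1 M HCl
Reagents that add atoms: water/hydroxide, O
Why: Hydrolysis of a vinylogous ester by addition–elimination at C2 (as in methoxyquinone to hydroxyquinone conversions); no acid is present that could cyclise the prenyl group onto the new OH.

**Step 8 (key step)**
Reactants: 7; 12 (1.3 equiv)
Product: 13, triquetrumone A
Conditions: degassed AcOH, N2, rt to 50 °C
Reagents that add atoms: none
Why: Proposed new method: C3 of enaminone 7 adds to C5 of quinone 12 (β to the C1=O that is not part of the vinylogous acid), the adduct aromatises to the triol, and the OH ortho to the new C–C bond (next to the prenyl carbon) attacks the C2 iminium/amidine carbon and expels pyrrolidinium, forming the furan and leaving the 4',5'-catechol free in a redox-neutral, atom-balanced step; the closest known reaction is the Nenitzescu-type synthesis of 3-acyl-5-hydroxybenzofurans from tertiary enaminones and 1,4-benzoquinones in AcOH (also the Lewis-acid annulation of α-oxoketene dithioacetals with quinones).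

## Compound list

1 | 2-methylphloroglucinol (2-methylbenzene-1,3,5-triol) | Cc1c(O)cc(O)cc1O | starting material
2 | 1-(2,4,6-trihydroxy-3-methylphenyl)ethan-1-one | CC(=O)c1c(O)cc(O)c(C)c1O | intermediate
3 | 5,7-dihydroxy-6-methyl-2-(methylsulfanyl)-4H-chromen-4-one | CSc1cc(=O)c2c(O)c(C)c(O)cc2o1 | intermediate
4 | prenal (3-methylbut-2-enal) | CC(C)=CC=O | starting material
5 | 5-hydroxy-6,8,8-trimethyl-2-(methylsulfanyl)-4H,8H-pyrano[2,3-h]chromen-4-one | CSc1cc(=O)c2c(O)c(C)c3OC(C)(C)C=Cc3c2o1 | intermediate
6 | pyrrolidine | C1CCNC1 | starting material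
7 | 5-hydroxy-6,8,8-trimethyl-2-(pyrrolidin-1-yl)-4H,8H-pyrano[2,3-h]chromen-4-one | Cc1c(O)c2c(=O)cc(N3CCCC3)oc2c2C=CC(C)(C)Oc12 | intermediate
8 | 1,2,4-trimethoxybenzene | COc1ccc(OC)c(OC)c1 | starting material
9 | prenyl bromide (1-bromo-3-methylbut-2-ene) | CC(C)=CCBr | starting material
10 | 1,2,4-trimethoxy-3-(3-methylbut-2-en-1-yl)benzene | COc1ccc(OC)c(CC=C(C)C)c1OC | intermediate
11 | 2-methoxy-3-(3-methylbut-2-en-1-yl)-1,4-benzoquinone | COC1=C(CC=C(C)C)C(=O)C=CC1=O | intermediate
12 | 2-hydroxy-3-(3-methylbut-2-en-1-yl)-1,4-benzoquinone | CC(C)=CCC1=C(O)C(=O)C=CC1=O | intermediate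
13 | triquetrumone A (achiral) | CC(C)=CCc1c(O)c(O)cc2c1oc1oc3c4c(c(C)c(O)c3c(=O)c12)OC(C)(C)C=C4 | target

## Summary

**Total steps:** 8. **Longest linear sequence:** 5 (steps 1, 2, 3, 4, 8); the quinone branch is 4 (steps 5, 6, 7, 8).

**Three steps most likely to fail**

1. **Step 8** (unprecedented enaminone partner; a hydroxyquinone is a weak electrophile; the chromene could compete). Fallback: replace the quinone annulation with cross-coupling. Iodinate 7 at C3 (NIS), Suzuki-couple with a 2-hydroxy-4,5-bis(MOM-oxy)-3-prenylphenylboronate, then close the furan by acid-mediated displacement of pyrrolidine by the 2'-OH and remove the MOM groups.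
2. **Step 2** (6-methyl versus 8-methyl closure is only kinetically biased, and the polyanion/CS2 chemistry is demanding on a triphenol). Fallback: build the pyrone oxygen-first. Engage the one OH of 1 not flanked by methyl in an oxa-Michael addition to a β-chloro-β-(pyrrolidinyl)acrylate (or ynamine ester), then close by intramolecular Friedel–Crafts acylation onto either of the two equivalent ortho carbons. The regiochemistry then rests on reaction at the unhindered OH, and 7's des-chromene analogue is reached without the thioether.
3. **Step 7** (hydroxybenzoquinones with free C5/C6 can decompose in base). Fallback: avoid the methoxyquinone. Tris-MOM-protect 1,2,4-benzenetriol, lithiate and prenylate at C3, remove the MOM groups (HCl/MeOH), and oxidise the resulting 3-prenylbenzene-1,2,4-triol (Ag2O or air) to 12 immediately before or in the pot of step 8.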